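**Plan**

Retrosynthesis: the side-chain C9'–C10' bond is cut first (as a C9'=C10' alkene, by cross-metathesis), then the O5–CH3 bond, and last the ring C3–C1' bond (three-component reductive alkylation of a dihydroxybenzoquinone with an ω-alkenal and a hydride donor).
Forward: no ring is built; the bought quinone ring is C-alkylated at C3 with a ten-carbon alkenyl chain (step 1), etherified at O5 only (step 2), the chain is completed by joining C9' to C10' (step 3), and the alkene is saturated with reduction and aerial re-oxidation of the ring (step 4).
Enabling feature: C9'–C10' is a plain CH2–CH2 link, eight methylenes away from ring C3, so it can be made as a C=C that leaves no trace after hydrogenation. The quinone ring (C1–C6) offers only the tetrasubstituted C2=C3 and the electron-poor, methoxy-bearing C5=C6 bonds, both inert to ruthenium carbenes, so the union can be run on the unprotected core.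
Stereochemistry: the target has no stereocentre; the only stereo-elements made on the way (the C9'=C10' geometry and the exocyclic C=C of the step 1 intermediate) are erased by reduction.
Oxygen pattern: the C3 chain shields O2, so etherification goes to O5, and the final hydroquinone can only re-oxidise to the C1/C4 quinone because O5 is methylated.

Key step: step 3

Remark: ring atoms are numbered as in the target (C1=O, C2–OH, C3–chain, C4=O, C5–OMe, C6–H) and chain atoms C1'–C16' from the ring; dec-9-enal is taken as a commercial aldehyde (otherwise one oxidation from commercial dec-9-en-1-ol).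

**Route**

Step 1
Reactants: 1 2,5-dihydroxy-1,4-benzoquinone; 2 dec-9-enal
Product: 4 3-(dec-9-en-1-yl)-2,5-dihydroxy-1,4-benzoquinone, via alkylidene trione 3 (not isolated)
Conditions: Hantzsch ester (1.1 equiv), L-proline (20 mol%), CH2Cl2–EtOH, rt; 1 (1.3 equiv), 2 added slowly
Reagents that add atoms: none
Why: Three-component reductive alkylation (Knoevenagel condensation followed by Hantzsch-ester transfer hydrogenation), in which the proline-derived iminium ion of 2 is attacked by the nucleophilic C3 of the vinylogous acid 1, loss of water gives the strongly electrophilic alkylidene trione 3, and 3 takes up hydride at C1' while the isolated C9'=C10' bond is left untouched.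

Step 2
Reactants: 4 3-(dec-9-en-1-yl)-2,5-dihydroxy-1,4-benzoquinone
Product: 5 3-(dec-9-en-1-yl)-2-hydroxy-5-methoxy-1,4-benzoquinone
Conditions: MeOH, H2SO4 (cat.), 50 °C
Reagents that add atoms: methanol, CO
Why: Acid-catalysed Fischer-type etherification of a vinylogous carboxylic acid by addition–elimination of methanol at the hydroxyl-bearing ring carbon, which should occur at C5 (neighbour C6–H) and not at C2, because C2 is shielded between C1=O and the C3 chain and its ether would be twisted out of conjugation, in line with the known resistance of 3-alkyl-2-hydroxyquinones to this etherification.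

Step 3
Reactants: 5 3-(dec-9-en-1-yl)-2-hydroxy-5-methoxy-1,4-benzoquinone; 6 oct-1-ene
Product: 7 2-hydroxy-3-(hexadec-9-en-1-yl)-5-methoxy-1,4-benzoquinone (E/Z mixture at C9'=C10')
Conditions: Hoveyda–Grubbs II (3 mol%), 6 (6 equiv), CH2Cl2, 40 °C, Ar sweep
Reagents that add atoms: none
Why: Olefin cross-metathesis: the Ru alkylidene adds to the terminal C9'=C10' vinyl group of 5 and to oct-1-ene by [2+2] cycloaddition, the ruthenacyclobutanes revert, ethene leaves and the heptylidene unit of 6 is delivered to C9', forming the C9'=C10' bond of the full C16 chain. The closest known reaction type is the cross-metathesis of two unhindered terminal alkenes with a second-generation Ru–NHC catalyst, which tolerates quinones and protons of carboxylic-acid strength. No ring is closed and no stereocentre is formed; the E/Z geometry of the new alkene is not controlled and need not be, since step 4 saturates it. The step needs cross- over homo-coupling, which should be secured by the excess of the cheap, volatile partner 6 and by the fact that any homodimer of 5 remains a metathesis-active 1,2-disubstituted alkene that is drawn back into the cross product. It needs chemoselectivity for the side-chain vinyl group, secured by the ring itself: C2=C3 is tetrasubstituted and C5=C6 is an electron-poor, methoxy-substituted enone bond, and neither engages the carbene. It needs the double bond to stay in place (a migrated alkene would give C15 or C17 homologues), which the benzoquinone unit of 5 should help to secure, since benzoquinones are used as additives that intercept the Ru–H species responsible for migration.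

Step 4
Reactants: 7 2-hydroxy-3-(hexadec-9-en-1-yl)-5-methoxy-1,4-benzoquinone
Product: 9 3-hexadecyl-2-hydroxy-5-methoxy-1,4-benzoquinone, via benzenetriol 8 (not isolated)
Conditions: H2 (1 atm), 10% Pd/C, EtOAc, rt; filter (Celite); then air, rt
Reagents that add atoms: none
Why: Heterogeneous hydrogenation saturates the C9'=C10' bond and reduces the quinone to the benzene-1,2,4-triol 8, which on contact with air should be re-oxidised (hydroquinone autoxidation, the event that also closes the presumed biosynthesis of the lipid benzoquinones) to the 2-hydroxy-1,4-quinone, the only quinone open to it because O5 is methylated and only the C1/C4 oxygen pair is para and free.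

**Compound list**

1 | 2,5-dihydroxy-1,4-benzoquinone | O=C1C=C(O)C(=O)C=C1O | starting material
2 | dec-9-enal | C=CCCCCCCCC=O | starting material
3 | 3-(dec-9-en-1-ylidene)-5-hydroxycyclohex-5-ene-1,2,4-trione (exocyclic C=C geometry not defined) | O=C1C=C(O)C(=O)C(=CCCCCCCCC=C)C1=O | intermediate
4 | 3-(dec-9-en-1-yl)-2,5-dihydroxy-1,4-benzoquinone | C=CCCCCCCCCC1=C(O)C(=O)C=C(O)C1=O | intermediate
5 | 3-(dec-9-en-1-yl)-2-hydroxy-5-methoxy-1,4-benzoquinone | C=CCCCCCCCCC1=C(O)C(=O)C=C(OC)C1=O | intermediate
6 | oct-1-ene | C=CCCCCCC | starting material
7 | 2-hydroxy-3-(hexadec-9-en-1-yl)-5-methoxy-1,4-benzoquinone (E/Z mixture) | CCCCCCC=CCCCCCCCCC1=C(O)C(=O)C=C(OC)C1=O | intermediate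
8 | 3-hexadecyl-5-methoxybenzene-1,2,4-triol | CCCCCCCCCCCCCCCCc1c(O)c(O)cc(OC)c1O | intermediate
9 | 3-hexadecyl-2-hydroxy-5-methoxy-1,4-benzoquinone | CCCCCCCCCCCCCCCCC1=C(O)C(=O)C=C(OC)C1=O | target

**Summary**

Total step count: 4
Longest linear sequence: 4 steps (1 → 4 → 5 → 7 → 9)

Three steps most likely to fail:

Step 3. The ruthenium carbene may be deactivated by the acidic, potentially chelating hydroxyquinone, or the metathesis may stall at homodimers. The fallback sets out from 2 and comes back at 7; it moves the metathesis in front of the quinone chemistry. Dec-9-enal 2 and oct-1-ene 6 are cross-metathesised (Hoveyda–Grubbs II, CH2Cl2, 40 °C) to hexadec-9-enal F1. F1 is then combined with 1, Hantzsch ester and L-proline; Knoevenagel condensation gives 3-(hexadec-9-en-1-ylidene)-5-hydroxycyclohex-5-ene-1,2,4-trione F2, which is reduced in the flask to 3-(hexadec-9-en-1-yl)-2,5-dihydroxy-1,4-benzoquinone F3. Etherification of F3 at O5 (MeOH, cat. H2SO4) gives 7.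

Step 1. A second alkylation at C6, Michael trapping of the alkylidene trione by a second molecule of 1, or reduction of the quinone by the dihydropyridine may erode the mono-alkylation. The fallback sets out from 1 and comes back at 4; it replaces the ionic condensation/hydride sequence by a radical alkylation. Bis(undec-10-enoyl) peroxide F4 is made from commercial undec-10-enoyl chloride with H2O2 and NaOH, then heated with 1 in acetic acid at about 95 °C. Decarboxylation gives the dec-9-enyl radical, which adds to C3 of 1, and the adduct radical is oxidised by further peroxide to give 4.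

Step 2. The etherification may stop short of completion or lose its O5 selectivity. The fallback sets out from 4 and comes back at 5; it makes the selection in a hydrolysis instead of an etherification. Both hydroxyl groups are methylated (MeI, Ag2O, CHCl3) to 3-(dec-9-en-1-yl)-2,5-dimethoxy-1,4-benzoquinone F5. The C2 methoxyl of F5, twisted out of conjugation by the C3 chain and therefore the more labile vinylogous ester, is then hydrolysed selectively (70% HClO4, 1,4-dioxane, rt) to give 5.

Further compounds
F1 | step 3 | hexadec-9-enal (E/Z mixture) | CCCCCCC=CCCCCCCCC=O
F2 | step 3 | 3-(hexadec-9-en-1-ylidene)-5-hydroxycyclohex-5-ene-1,2,4-trione | O=C1C=C(O)C(=O)C(=CCCCCCCCC=CCCCCCC)C1=O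
F3 | step 3 | 3-(hexadec-9-en-1-yl)-2,5-dihydroxy-1,4-benzoquinone | CCCCCCC=CCCCCCCCCC1=C(O)C(=O)C=C(O)C1=O
F4 | step 1 | bis(undec-10-enoyl) peroxide | C=CCCCCCCCCC(=O)OOC(=O)CCCCCCCCC=C
F5 | step 2 | 3-(dec-9-en-1-yl)-2,5-dimethoxy-1,4-benzoquinone | C=CCCCCCCCCC1=C(OC)C(=O)C=C(OC)C1=O
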